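The numbers of this flask were chosen freely; the flask was simulated.

Amounts first: these flasks hold the same substrate and reagent and differ in their initiator charge.

| setting | Tuesday's | Saturday's | Friday's | Monday's |
|---|---|---|---|---|
| substrate | 0.25 M | 0.25 M | 0.25 M | 0.25 M |
| reagent | 0.500 M | 0.500 M | 0.500 M | 0.500 M |
| initiator | 20 mM | 40 mM | 80 mM | 150 mM |
| time | 3.0 d | 3.0 d | 3.0 d | 3.0 d |

    substrate + initiating radical → capped initiator + first chain carrier (k1 = 2.9 × 10⁵ M⁻¹ min⁻¹)
    2 substrate → self-condensation product (k2 = 7.2 × 10⁻⁴ M⁻¹ min⁻¹)
    reagent + first chain carrier → target + second chain carrier (k3 = 3900 M⁻¹ min⁻¹)
    substrate + second chain carrier → by-product + first chain carrier (k4 = 44000 M⁻¹ min⁻¹)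
    2 first chain carrier → ended chains B (k5 = 5 × 10⁸ M⁻¹ s⁻¹)
    2 second chain carrier → ended chains A (k6 = 3 × 10⁶ M⁻¹ s⁻¹)
    initiator → 2 initiating radical (k7 = 3.5 × 10⁻⁴ min⁻¹)

- percentages count the substrate that a species holds: one ended chains B or self-condensation product counts as two
- a step written with two of one species runs at k times the square of its concentration and takes two of it each time
- "hardly changes" means that all values lie within two and a half points (for a concentration: within two and a half percent of the largest)
- run time (Tuesday's): 3.0 d
- a step back or a flat step of under half a percent of the largest counts as no turn

- [target] at the end for Tuesday's, Saturday's, Friday's, Monday's, in this order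
- how that number moves from the first to the last of them (falls all the way / hardly changes / falls, then rises / rises all the way / rises, then falls)

You asked for a quick number, so I reckoned the chain itself. Reagent is consumed by first chain carrier in a pseudo-first-order way, so I needed that carrier's level. Radicals arrived as initiator decayed, and first chain carriers left in pairs as ended chains B. At the charge, that ending outran the ending of second chain carriers by about 5300 times. I therefore balanced arrival against that pair step, and substrate dropped out of the sum while it lasted.

For Tuesday's this set an opening carrier level of 1.53 × 10⁻⁸ M. The level follows the square root of the initiator left, so it integrates in closed form, and the 3.0 d counted as 2.10 d at the opening level. Multiplying the reagent-step constant by both gave Tuesday's chain dose, 0.181, the natural logarithm of reagent charged over reagent left. With other settings held, it grows as the square root of the initiator charge. So I committed to Tuesday's reagent at 83.4% of its charge and target at 33.0% of the substrate charged.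

Each radical delivered also places one share of substrate in ended chains B. Friday's dose asked for 60.6% of the substrate as target, and I reckoned the claim of its radicals at 49.9%, together more than the charge. I expected Friday's chain to stop short of its dose, with substrate as limiting reagent, and the row to rise and then fall.

The forecast gave 0.082 M, 0.109 M, 0.104 M and 0.092 M, rises, then falls, holding that “more of it is lost to capping radicals”.

The simulation gave 0.0826 M, 0.112 M, 0.107 M and 0.0955 M, rises, then falls.

Tuesday's ended with reagent at 83.5% of its charge and target at 33.0% of the substrate charged. Saturday's dose is 0.255, which gives 45.1%, and Saturday's held 44.8% with substrate down to 1.20%. Monday's target stays this low partly because first chain carriers end each other: Monday's gave 0.0955 M with that step and 0.248 M without it.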